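Numbering is that of the eudesmanes (ring A: C1–C5 and C10; ring B: C5–C10; C11–C13 on C7; C14 on C10; C15 on C4). The retrosynthesis cuts the C5–OOH bond (ene reaction of O2 with a Δ4 alkene) and the C3–O acyl bond, returns C3 to a ketone and C12 to a methyl group, and then opens ring A of (+)-α-cyperone at C4=C5 and C10–C1.
Enabling feature: ring B with the C5 carbonyl carbon, the C10 methyl (C14) and the three-carbon branch on C7 is dihydrocarvone atom for atom, and C1–C2–C3–C4(C15) is pent-1-en-3-one. The one hard atom is quaternary C10, whose methyl must be cis to the C7 branch.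
Forward: ring B is bought as (R)-carvone; ring A is closed onto it by a chiral-imine Michael addition (C10–C1) and an aldol condensation (C4=C5). C12 is then oxidised to the methyl ester, C3 is reduced and angeloylated, and the hydroperoxide is installed last.
Stereochemistry: C7 from (R)-carvone; C10 from the (R)-1-phenylethylamine auxiliary; C3 from axial hydride attack anti to C14; C5 from α-face attack of singlet oxygen anti to C14; the Z ester alkene from angelic acid.

Key step: step 3

Remark: α and β denote the faces of the bicycle opposite to and on the side of C14. Dihydrocarvone and its imine are carried as mixtures of epimers at the methyl-bearing carbon, which becomes trigonal in the enamine of the key step; only the major epimer is drawn.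

Step 1
Reactants: 1 (R)-(−)-carvone
Product: 2 (+)-dihydrocarvone
Conditions: Zn dust, KOH, EtOH–H2O, reflux
Reagents that add atoms: none
Why: Zinc in aqueous alcoholic alkali is a dissolving-metal conjugate reduction that saturates only the enone C=C and leaves the isolated isopropenyl alkene and the C5 stereocentre (the later C7) untouched, while the configuration of the new C2 centre is irrelevant because it is erased in step 3.

Step 2
Reactants: 2 (+)-dihydrocarvone; 3 (R)-(+)-1-phenylethylamine
Product: 4 (E)-ketimine of 2 with 3
Conditions: p-toluenesulfonic acid (cat.), toluene, reflux, Dean–Stark; used crude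
Reagents that add atoms: none
Why: Acid-catalysed condensation of a ketone with a primary amine under azeotropic removal of water (imine formation) should give the ketimine with the nitrogen substituent anti to the branched α-carbon, and neither the C5 centre nor the benzylic centre is at risk.

Step 3
Reactants: 4 (E)-ketimine; 5 pent-1-en-3-one
Product: 10 (+)-α-cyperone, via enamine tautomer 6 (not isolated), via Michael adduct imine 7 (not isolated), via 1,5-diketone 8 (not isolated), via ketol 9 (not isolated)
Conditions: 5 (1.5 equiv), THF, rt, dark, 3–5 d; then 10% aq AcOH, rt; extractive removal of the amine salt; then NaOMe, MeOH, rt → 50 °C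
Reagents that add atoms: none
Why: The imine equilibrates with its tetrasubstituted secondary enamine 6, whose C10 adds to the β-carbon of 5 in a compact, chair-like aza-ene transition state that passes N–H to the α-carbon of the enone and gives imine 7 with the new C10–C1 bond; this is the deracemising Michael addition of chiral 1-phenylethylamine imines, followed after hydrolysis to 8 by the aldol half of a Robinson annulation. Ring A closes when the C4 enolate of the ethyl ketone attacks the C5 carbonyl, a 6-(enolendo)-exo-trig aldol addition to ketol 9, and E1cB loss of water then places the alkene at C4=C5 in conjugation with C3=O. The only new stereocentre, quaternary C10, is controlled by the (R) centre of the auxiliary: with the benzylic C–H in the enamine plane to avoid allylic strain, the phenyl group covers one face and 5 is delivered to the other, the α face, so that C14 ends up β and cis to the C7 isopropenyl group. The step needs regioselectivity for C10 over C6, secured because only the more substituted enamine tautomer holds N–H syn to the reacting carbon and because 7 cannot re-enter the cycle at C10. It also needs facial selectivity against the ring's own preference for axial entry of the acceptor on the β face (which would give the 10-epimer), and the auxiliary, chosen as (R), is expected to override this. C7 is untouched throughout, and both C2 epimers of 4 converge on the same enamine.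

Step 4
Reactants: 10 (+)-α-cyperone
Product: 12 (7R,10S)-3-oxoeudesma-4,11(13)-dien-12-al, via 12-hydroxy-α-cyperone 11 (not isolated)
Conditions: SeO2 (0.3 equiv), t-BuOOH (3 equiv), CH2Cl2, 0 °C → rt; filter, then activated MnO2, CH2Cl2, rt
Reagents that add atoms: tert-butyl hydroperoxide, CC(C)(C)OO (terminal oxygen source); selenium dioxide, O=[Se]=O (oxygen carrier)
Why: Riley-type allylic oxidation (ene reaction of SeO2 at the electron-rich 1,1-disubstituted alkene followed by a [2,3]-sigmatropic shift) should functionalise the C12 methyl group, which is favoured over the C7 methine at the disubstituted alkene terminus, while the electron-poor enone alkene does not engage, and MnO2 then converges the alcohol–aldehyde mixture on the enal by allylic alcohol oxidation.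

Step 5
Reactants: 12 (7R,10S)-3-oxoeudesma-4,11(13)-dien-12-al
Product: 13 (7R,10S)-3-oxoeudesma-4,11(13)-dien-12-oic acid
Conditions: NaClO2, NaH2PO4, 2-methylbut-2-ene, t-BuOH/H2O, 0 °C → rt
Reagents that add atoms: sodium chlorite, [Na+].[O-]Cl=O
Why: Pinnick oxidation converts the conjugated aldehyde into the acid through chlorous acid addition and fragmentation without touching the alkenes or the C7 centre, the hypochlorous acid formed being trapped by 2-methylbut-2-ene.

Step 6
Reactants: 13 (7R,10S)-3-oxoeudesma-4,11(13)-dien-12-oic acid
Product: 14 methyl (7R,10S)-3-oxoeudesma-4,11(13)-dien-12-oate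
Conditions: MeI, KHCO3, DMF, rt
Reagents that add atoms: iodomethane, CI
Why: SN2 O-methylation of the carboxylate with iodomethane under bicarbonate, a base too weak to enolise the enone, gives the methyl ester and avoids diazoalkanes that could add to the acrylate.

Step 7
Reactants: 14 methyl (7R,10S)-3-oxoeudesma-4,11(13)-dien-12-oate
Product: 15 methyl (3S,7R,10S)-3-hydroxyeudesma-4,11(13)-dien-12-oate (3β-OH)
Conditions: NaBH4, CeCl3·7H2O, MeOH, −20 °C
Reagents that add atoms: none
Why: Luche reduction delivers hydride 1,2 to the cerium-activated enone carbonyl, axially from the α face anti to the angular C14 methyl, to set the equatorial 3β-alcohol (3S), and the hard alkoxyborohydride at low temperature should leave the methyl acrylate unreduced.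

Step 8
Reactants: 15 methyl (3S,7R,10S)-3-hydroxyeudesma-4,11(13)-dien-12-oate; 16 angelic acid
Product: 18 methyl (3S,7R,10S)-3-angeloyloxyeudesma-4,11(13)-dien-12-oate, via mixed anhydride 17 (not isolated)
Conditions: 16 (3 equiv), 2,4,6-trichlorobenzoyl chloride, Et3N, toluene, rt; then 15, 80 °C
Reagents that add atoms: none
Why: Yamaguchi-type acylation through the mixed anhydride, run without a nucleophilic catalyst, lets the alcohol attack the unhindered angeloyl carbonyl with retention at C3, and the absence of DMAP-type catalysts avoids the addition–elimination pathway that isomerises angelates (Z) to tiglates (E).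

Step 9
Reactants: 18 methyl (3S,7R,10S)-3-angeloyloxyeudesma-4,11(13)-dien-12-oate
Product: 19 methyl (3S,5S,7R,10S)-3-angeloyloxy-5-hydroperoxyeudesma-4(15),11(13)-dien-12-oate (target)
Conditions: O2, 5,10,15,20-tetraphenylporphyrin (cat.), white LED, CH2Cl2, −20 °C; no reductive work-up, cold chromatography
Reagents that add atoms: dioxygen, O=O
Why: In the Schenck ene reaction singlet oxygen should attack the electron-rich tetrasubstituted C4=C5 bond (the acrylate and angelate alkenes are electron-poor and far slower) from the α face anti to the axial C14 methyl, bond to C5 and take a hydrogen from the freely rotating C15 methyl, since H-6α is pseudo-equatorial and poorly aligned and H-3α is deactivated by the geminal acyloxy group, which gives the 5α-hydroperoxide (5S) with the exocyclic C4=C15 alkene.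

Compound list
1 | (R)-(−)-carvone, (5R)-2-methyl-5-(prop-1-en-2-yl)cyclohex-2-en-1-one | C=C(C)[C@@H]1CC=C(C)C(=O)C1 | starting material
2 | (+)-dihydrocarvone, (2R,5R)-2-methyl-5-(prop-1-en-2-yl)cyclohexan-1-one (trans epimer drawn, carried with its C2 epimer) | C=C(C)[C@@H]1CC[C@@H](C)C(=O)C1 | intermediate
3 | (R)-(+)-1-phenylethylamine | C[C@@H](N)c1ccccc1 | starting material
4 | (E)-ketimine, (1R)-N-[(2R,5R)-2-methyl-5-(prop-1-en-2-yl)cyclohexylidene]-1-phenylethanamine | C=C(C)[C@@H]1CC[C@@H](C)/C(=N/[C@H](C)c2ccccc2)C1 | intermediate
5 | pent-1-en-3-one (ethyl vinyl ketone) | C=CC(=O)CC | starting material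
6 | secondary enamine tautomer, (1R)-N-[(5R)-2-methyl-5-(prop-1-en-2-yl)cyclohex-1-en-1-yl]-1-phenylethanamine | C=C(C)[C@@H]1CCC(C)=C(N[C@H](C)c2ccccc2)C1 | intermediate (not isolated)
7 | Michael adduct imine, the (R)-1-phenylethylamine imine of 8 at the ring carbonyl, nitrogen substituent anti to the quaternary carbon | C=C(C)[C@@H]1CC[C@@](C)(CCC(=O)CC)/C(=N/[C@H](C)c2ccccc2)C1 | intermediate (not isolated)
8 | 1,5-diketone, (2S,5R)-2-methyl-2-(3-oxopentyl)-5-(prop-1-en-2-yl)cyclohexan-1-one | C=C(C)[C@@H]1CC[C@@](C)(CCC(=O)CC)C(=O)C1 | intermediate (not isolated)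
9 | ketol, (7R,10S)-5-hydroxyeudesm-11-en-3-one (C4 and C5 not assigned; both are lost on dehydration) | C=C(C)[C@@H]1CC[C@@]2(C)CCC(=O)C(C)C2(O)C1 | intermediate (not isolated)
10 | (+)-α-cyperone, (4aS,7R)-1,4a-dimethyl-7-(prop-1-en-2-yl)-4,4a,5,6,7,8-hexahydronaphthalen-2(3H)-one | C=C(C)[C@@H]1CC[C@@]2(C)CCC(=O)C(C)=C2C1 | intermediate
11 | 12-hydroxy-α-cyperone, (7R,10S)-12-hydroxyeudesma-4,11(13)-dien-3-one | C=C(CO)[C@@H]1CC[C@@]2(C)CCC(=O)C(C)=C2C1 | intermediate (not isolated)
12 | (7R,10S)-3-oxoeudesma-4,11(13)-dien-12-al | C=C(C=O)[C@@H]1CC[C@@]2(C)CCC(=O)C(C)=C2C1 | intermediate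
13 | (7R,10S)-3-oxoeudesma-4,11(13)-dien-12-oic acid | C=C(C(=O)O)[C@@H]1CC[C@@]2(C)CCC(=O)C(C)=C2C1 | intermediate
14 | methyl (7R,10S)-3-oxoeudesma-4,11(13)-dien-12-oate | C=C(C(=O)OC)[C@@H]1CC[C@@]2(C)CCC(=O)C(C)=C2C1 | intermediate
15 | methyl (3S,7R,10S)-3-hydroxyeudesma-4,11(13)-dien-12-oate (3β-OH) | C=C(C(=O)OC)[C@@H]1CC[C@@]2(C)CC[C@H](O)C(C)=C2C1 | intermediate
16 | angelic acid, (Z)-2-methylbut-2-enoic acid | C/C=C(/C)C(=O)O | starting material
17 | mixed anhydride, (Z)-2-methylbut-2-enoic 2,4,6-trichlorobenzoic anhydride | C/C=C(/C)C(=O)OC(=O)c1c(Cl)cc(Cl)cc1Cl | intermediate (not isolated)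
18 | methyl (3S,7R,10S)-3-[(Z)-2-methylbut-2-enoyloxy]eudesma-4,11(13)-dien-12-oate (3β-angelate) | C=C(C(=O)OC)[C@@H]1CC[C@@]2(C)CC[C@H](OC(=O)/C(C)=C\C)C(C)=C2C1 | intermediate
19 | methyl (3S,5S,7R,10S)-5-hydroperoxy-3-[(Z)-2-methylbut-2-enoyloxy]eudesma-4(15),11(13)-dien-12-oate (3β-angeloyloxy, 5α-OOH; CNP0137897.1) | C=C(C(=O)OC)[C@@H]1CC[C@@]2(C)CC[C@H](OC(=O)/C(C)=C\C)C(=C)[C@]2(OO)C1 | target

Total step count: 9. Longest linear sequence: 9 steps (1 → 19); 3, 5 and 16 enter as purchased reagents.

Steps most likely to fail

Step 3. The auxiliary may not fully override the ring's preference for axial, β-face entry of the acceptor (a mismatched pairing), so that the C10 epimer is co-formed, and the slow addition leaves time for 5 to polymerise. The fallback keeps the C10–C1 Michael and C4–C5 aldol bond formation but replaces auxiliary control by substrate control through a temporary cyclopropane. Setting out from 2, HBr in AcOH adds across the isopropenyl group to give (2R,5R)-5-(2-bromopropan-2-yl)-2-methylcyclohexan-1-one F1. KOH in MeOH then closes the three-membered ring by intramolecular alkylation of the enolate on the CH2 side of the ketone, giving 2-carone F2. Base-mediated Robinson annulation of F2 with 5 (KOH, EtOH, 0 °C then reflux) can enolise only towards the methyl-bearing carbon. It should take up the vinyl ketone on the α face, away from the gem-dimethylcyclopropane on the β face, to give 6,11-cycloeudesm-4-en-3-one F3. HCl in EtOH opens the conjugated cyclopropane by homoconjugate addition to 11-chloroeudesm-4-en-3-one F4, and dehydrochlorination with NaOAc in AcOH at 100 °C, which should eliminate into a methyl group, comes back to the route at 10.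

Step 9. Hydrogen abstraction from C6 or C3 in place of C15, attack on the β face, or slow oxygenation of the angelate alkene would erode regio- and face selectivity, and the tertiary allylic hydroperoxide may rearrange on handling. The fallback oxygenates before acylation, with a bulky silyl ether as the C3 group and the hydroperoxide carried in masked form. Setting out from 15, TBSCl and imidazole in DMF give methyl 3β-(tert-butyldimethylsilyloxy)eudesma-4,11(13)-dien-12-oate F5. The ene reaction under the conditions of step 9, now with a larger group geminal to C15 and only one reactive alkene, should give methyl 3β-(tert-butyldimethylsilyloxy)-5α-hydroperoxyeudesma-4(15),11(13)-dien-12-oate F6. 2-Methoxypropene with catalytic pyridinium p-toluenesulfonate in CH2Cl2 at 0 °C masks the hydroperoxide as the 2-methoxyprop-2-yl peroxyketal of the silyl ether F7. Tetrabutylammonium fluoride buffered with AcOH in THF frees the 3β-hydroxy peroxyketal F8. Angeloylation as in step 8 gives the 3β-angeloyloxy peroxyketal F9, and AcOH/THF/H2O at rt removes the ketal, coming back to the route at 19.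

Step 4. The selenium oxidant may also attack the allylic positions of the enone (C6, C15) or over-oxidise, and conversion may stall at mixtures. The fallback uses ene-type allylic chlorination in place of oxygen transfer. Setting out from 10, Ca(OCl)2 with solid CO2 in CH2Cl2/H2O at 0 °C, which generates HOCl, should chlorinate only the isopropenyl group to give 12-chloroeudesma-4,11(13)-dien-3-one F10. Oxidation of this allylic chloride with N-methylmorpholine N-oxide and catalytic NaI in MeCN comes back to the route at 12.

Further compounds
F1 | step 3 | (2R,5R)-5-(2-bromopropan-2-yl)-2-methylcyclohexan-1-one | CC(C)(Br)[C@@H]1CC[C@@H](C)C(=O)C1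
F2 | step 3 | 2-carone, (1S,3R,6R)-3,7,7-trimethylbicyclo[4.1.0]heptan-2-one (C3 epimer equally usable) | CC1(C)[C@@H]2CC[C@@H](C)C(=O)[C@H]12
F3 | step 3 | 6,11-cycloeudesm-4-en-3-one, cyclopropane (C6, C7, C11) on the β face, C14 β | CC1(C)[C@@H]2CC[C@@]3(C)CCC(=O)C(C)=C3[C@H]12
F4 | step 3 | (7R,10S)-11-chloroeudesm-4-en-3-one | CC(C)(Cl)[C@@H]1CC[C@@]2(C)CCC(=O)C(C)=C2C1
F5 | step 9 | methyl (3S,7R,10S)-3-(tert-butyldimethylsilyloxy)eudesma-4,11(13)-dien-12-oate | C=C(C(=O)OC)[C@@H]1CC[C@@]2(C)CC[C@H](O[Si](C)(C)C(C)(C)C)C(C)=C2C1
F6 | step 9 | methyl (3S,5S,7R,10S)-3-(tert-butyldimethylsilyloxy)-5-hydroperoxyeudesma-4(15),11(13)-dien-12-oate | C=C(C(=O)OC)[C@@H]1CC[C@@]2(C)CC[C@H](O[Si](C)(C)C(C)(C)C)C(=C)[C@]2(OO)C1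
F7 | step 9 | methyl (3S,5S,7R,10S)-3-(tert-butyldimethylsilyloxy)-5-[(2-methoxypropan-2-yl)peroxy]eudesma-4(15),11(13)-dien-12-oate | C=C(C(=O)OC)[C@@H]1CC[C@@]2(C)CC[C@H](O[Si](C)(C)C(C)(C)C)C(=C)[C@]2(OOC(C)(C)OC)C1
F8 | step 9 | methyl (3S,5S,7R,10S)-3-hydroxy-5-[(2-methoxypropan-2-yl)peroxy]eudesma-4(15),11(13)-dien-12-oate | C=C(C(=O)OC)[C@@H]1CC[C@@]2(C)CC[C@H](O)C(=C)[C@]2(OOC(C)(C)OC)C1
F9 | step 9 | methyl (3S,5S,7R,10S)-3-[(Z)-2-methylbut-2-enoyloxy]-5-[(2-methoxypropan-2-yl)peroxy]eudesma-4(15),11(13)-dien-12-oate | C=C(C(=O)OC)[C@@H]1CC[C@@]2(C)CC[C@H](OC(=O)/C(C)=C\C)C(=C)[C@]2(OOC(C)(C)OC)C1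
F10 | step 4 | (7R,10S)-12-chloroeudesma-4,11(13)-dien-3-one | C=C(CCl)[C@@H]1CC[C@@]2(C)CCC(=O)C(C)=C2C1
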